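The readings stem from a simulated flask with made-up constants; scatter was added.

Racemization turns one hand of substrate into the other, so the two substrates and two products always sum to the charge, and the substrate sum gives the conversion. The excess of right-handed over left-handed substrate is a running balance: it gains the product excess times the fractional loss rate of substrate, and it decays at a relaxation rate. This is a dynamic kinetic resolution.

in all of them: left-handed substrate 0.054 M; right-handed substrate 0.054 M; racemization catalyst 1.4 mM
- alpha: partner 0.135 M; free catalyst 5.4 mM; run made earlier
- eta: partner 0.135 M; free catalyst 12 mM; run made earlier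
- zeta: partner 0.27 M; free catalyst 8.1 mM; run made earlier
- flask: partner 0.135 M; free catalyst 8.1 mM; time 15 min

| run | time / min | left-handed substrate / % | right-handed substrate / % |
|---|---|---|---|
| alpha | 0.667 | 22.0 | 28.0 |
| alpha | 1.33 | 17.3 | 20.2 |
| alpha | 2.00 | 15.6 | 16.8 |
| alpha | 3.00 | 13.5 | 13.4 |
| alpha | 5.00 | 11.1 | 11.5 |
| alpha | 10.0 | 8.5 | 9.1 |
| eta | 0.667 | 14.8 | 21.1 |
| eta | 2.00 | 11.5 | 12.3 |
| eta | 3.00 | 10.4 | 10.4 |
| eta | 5.00 | 8.4 | 8.9 |
| eta | 6.00 | 7.8 | 8.4 |
| eta | 10.0 | 5.8 | 7.0 |
| zeta | 0.833 | 5.0 | 8.4 |
| zeta | 2.50 | 2.3 | 1.7 |
| zeta | 4.00 | 1.2 | 1.1 |
| zeta | 6.00 | 1.0 | 0.9 |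
| zeta | 10.0 | 0.6 | 0.7 |

(each reading ± 0.3 percentage points)

- free catalyst is single-handed; left-handed substrate and right-handed substrate are mirror images of each other, charged as a racemate, each of them at the stated concentration
- an excess is the difference of the two amounts in percent of their sum
- an excess is below zero if the other one leads

1. part of the left-handed substrate and right-handed substrate charged together that has reacted at 15 min
2. excess of left-handed product over right-handed product in the product at 15 min
3. excess of right-handed substrate over left-handed substrate among what is left of the two at 15 min

In alpha the excess is back near zero by 3.00 min. Its area up to then, 0.160 min, divided by the natural logarithm of charged over remaining substrate, gives 0.122 min. This is the excess lag, the product excess over the relaxation rate, and multiplied by the fractional loss rate it gives the substrate excess once the excess follows the loss. Eta, with about twice the free catalyst, reads 0.137 min.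

The same balance at alpha's first reading, excess 12.0%, puts the relaxation rate at 2.69 min⁻¹, so my product excess is 32.8%. Alpha loses substrate at 0.218 min⁻¹ between 1.33 min and 2.00 min, and alpha and eta lose it at 0.0500 min⁻¹ and 0.0589 min⁻¹ late, each of these slower than that relaxation. In alpha, rate times time stays at 0.363 and 0.375. Taking the flask as the mean of alpha and eta, I reckon a loss rate of 0.0272 min⁻¹ at 15 min, 12.9% of substrate left, so 87.1% reacted, and a substrate excess of 0.332%.

The forecast differs on both excesses, giving 87%, 16% and 9%, on the view “so racemization is probably fading”.

The flask gives 86.8% reacted, a product excess of 33.8% and a substrate excess of 0.378%.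

    partner + free catalyst + left-handed substrate → free catalyst + left-handed product (k = 75.0 M⁻² s⁻¹)
    partner + free catalyst + right-handed substrate → free catalyst + right-handed product (k = 31.0 M⁻² s⁻¹)
    left-handed substrate + racemization catalyst ⇌ right-handed substrate + racemization catalyst, rate k3*[racemization catalyst]*[left-handed substrate] forward; the back reaction follows from the equilibrium constant (k = 15.0 M⁻¹ s⁻¹)
    2 free catalyst → spent catalyst (k = 3.20 M⁻¹ s⁻¹)

The forward racemization half-life, 0.55 min, is short against the 15 min of the run. Divided by the lag, the flask's substrate excess stands for a loss rate of 0.0310 min⁻¹. A neighbour flask, the same but with a quarter of the racemization catalyst, takes the lag scaled up to 0.489 min, which at that loss rate gives 1.52%, and that neighbour stands at a substrate excess of 1.74%.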